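**Strategy.** The plan cuts the C9–C11 bond of cyclohexane ring C (C8, C9, C11–C14) of the bicyclo[3.2.1]octane. C9 is β to the lactone carbonyl C7 through C8, so a spiro δ-lactone with a C8=C9 double bond (ring O–C20–C10–C9=C8–C7) is a radical acceptor. A primary C11 radical, made from a bromide at the end of the C14–C13–C12–C11 chain on C8, adds 6-endo to C9: one operation closes ring C and sets C9 under control of the quaternary spiro carbon C10. C8 is then acylated by a C15 Weinreb amide to close ring D; the C3–O–C6 ether bridge is closed last by oxa-Michael addition.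

Key step: step 10

Remark (numbering): atoms are numbered as in the kaurane skeleton: C1 ring-A ketone, C2, C3 (CH–O), C4 (CMe2), C5, C6 (ether OCH2), C7 (lactone C=O), C8, C9, C10 (spiro carbon), C11–C14, C15 (cyclopentanone C=O), C16 (carbinol), C17 (its methyl), C20 (lactone OCH2).
Remark (assumption): 4,4-dimethylcyclohexa-2,5-dien-1-one and 2-(4-oxocyclohexyl)acetic acid are taken as purchased; in steps 1 and 5 the antipode of the chiral ligand is chosen to give the configuration drawn, the sense of induction being confirmed at that stage.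

Step 1
Reactants: 1 4,4-dimethylcyclohexa-2,5-dien-1-one
Product: 2 (5S)-5-ethenyl-4,4-dimethylcyclohex-2-en-1-one
Conditions: [Rh(cod)2]BF4 (3 mol %), (S)-BINAP (antipode as required), CH2=CHBF3K (1.1 equiv), toluene/H2O, 100 °C
Reagents that add atoms: potassium vinyltrifluoroborate, [K+].C=C[B-](F)(F)F
Why: Hayashi–Miyaura rhodium-catalysed asymmetric 1,4-addition of the alkenyl boron reagent should desymmetrise the achiral dienone, the chiral bisphosphine choosing one enantiotopic enone face so that C5 is set as (S).

Step 2
Reactants: 2 (5S)-5-ethenyl-4,4-dimethylcyclohex-2-en-1-one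
Product: 4 (5R,6S)-6-(dimethoxymethyl)-5-ethenyl-4,4-dimethylcyclohex-2-en-1-one, via silyl dienol ether 3 (not isolated)
Conditions: LDA, THF, −78 °C; TMSCl; then HC(OMe)3, TMSOTf (10 mol %), CH2Cl2, −78 °C
Reagents that add atoms: trimethyl orthoformate, COC(OC)OC
Why: LDA removes the only enolisable (α′, C10) proton and the 2-silyloxydiene should be attacked at C10 by the orthoformate-derived dimethoxycarbenium ion (Noyori-type Mukaiyama aldol with an orthoester) anti to the vinyl group; the C10 configuration is of no consequence because C10 is planarised again in step 3.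

Step 3
Reactants: 4 (5R,6S)-6-(dimethoxymethyl)-5-ethenyl-4,4-dimethylcyclohex-2-en-1-one
Product: 5 (5S,6S)-6-(dimethoxymethyl)-5-ethenyl-6-(hydroxymethyl)-4,4-dimethylcyclohex-2-en-1-one
Conditions: LDA, THF, −78 °C, 15 min; CH2O (gas, from paraformaldehyde), −78 °C; aq. NH4Cl
Reagents that add atoms: formaldehyde, C=O
Why: Aldol addition of the lithium enolate to monomeric formaldehyde at −78 °C (short enolate lifetime, to avoid β-loss of methoxide) should occur anti to the pseudo-axial vinyl group on C5, so that the hydroxymethyl group (C20) is trans and the acetal carbon (C9) cis to vinyl, which fixes the quaternary C10.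

Step 4
Reactants: 6 2-(4-oxocyclohexyl)acetic acid
Product: 7 N-methoxy-N-methyl-2-(4-oxocyclohexyl)acetamide
Conditions: MeNHOMe·HCl, EDCI, Et3N, DMAP (cat.), CH2Cl2, 0 °C to rt
Reagents that add atoms: N,O-dimethylhydroxylamine hydrochloride, CNOC.Cl
Why: Carbodiimide amide coupling gives the Weinreb amide, chosen because its α-protons are far less acidic than those of a lactone and because it acylates enolates without over-reaction.

Step 5
Reactants: 7 N-methoxy-N-methyl-2-(4-oxocyclohexyl)acetamide
Product: 8 N-methoxy-N-methyl-2-[(4S)-7-oxooxepan-4-yl]acetamide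
Conditions: Sc(OTf)3 (5 mol %), chiral N,N′-dioxide ligand (6 mol %), m-CPBA, EtOAc, −20 °C
Reagents that add atoms: m-chloroperbenzoic acid, OOC(=O)c1cccc(Cl)c1
Why: Catalytic enantioselective Baeyer–Villiger oxidation should desymmetrise the 4-substituted cyclohexanone, the chiral Sc(III) complex deciding which of the two enantiotopic α-methylene groups migrates and thereby setting C13.

Step 6
Reactants: 8 N-methoxy-N-methyl-2-[(4S)-7-oxooxepan-4-yl]acetamide
Product: 9 (4R)-6-bromo-4-{2-[methoxy(methyl)amino]-2-oxoethyl}hexanoic acid
Conditions: HBr (33 % in AcOH), CH2Cl2, 0 °C to rt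
Reagents that add atoms: hydrogen bromide, Br
Why: Acidolysis of the ε-lactone by HBr (SN2 attack of bromide on the O–CH2 carbon of the protonated lactone) should give the ω-bromo acid, with the stereocentre untouched and the amide inert at room temperature.

Step 7
Reactants: 5 (5S,6S)-6-(dimethoxymethyl)-5-ethenyl-6-(hydroxymethyl)-4,4-dimethylcyclohex-2-en-1-one; 9 (4R)-6-bromo-4-{2-[methoxy(methyl)amino]-2-oxoethyl}hexanoic acid
Product: 10 [(1S,6S)-1-(dimethoxymethyl)-6-ethenyl-5,5-dimethyl-2-oxocyclohex-3-en-1-yl]methyl (4R)-6-bromo-4-{2-[methoxy(methyl)amino]-2-oxoethyl}hexanoate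
Conditions: EDCI·HCl, DMAP, CH2Cl2, 0 °C to rt
Reagents that add atoms: none
Why: Steglich esterification of the neopentyl primary alcohol with the unhindered acid, neither partner offering a competing nucleophile or acyl donor.

Step 8
Reactants: 10 acetal ester
Product: 11 [(1S,6S)-6-ethenyl-1-formyl-5,5-dimethyl-2-oxocyclohex-3-en-1-yl]methyl (4R)-6-bromo-4-{2-[methoxy(methyl)amino]-2-oxoethyl}hexanoate
Conditions: TFA/H2O/CH2Cl2, 0 °C to rt
Reagents that add atoms: water, O
Why: Aqueous acid hydrolysis of the dimethyl acetal frees the non-enolisable C9 aldehyde without touching ester, amide, bromide or alkenes.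

Step 9
Reactants: 11 aldehyde ester
Product: 14 spiro enoate lactone (C8=C9; C8 carries the (2R)-4-bromo-2-{2-[methoxy(methyl)amino]-2-oxoethyl}butyl chain; C5 and C10 as in 5), via hydroxy lactone 12 (not isolated), via mesylate 13 (not isolated)
Conditions: LiHMDS (1.1 equiv), THF, −78 °C; MsCl, −78 to 0 °C; DBU, 0 °C to rt
Reagents that add atoms: none
Why: Intramolecular aldol addition of the ester enolate (the amide α-CH2 is far less acidic) to the non-enolisable aldehyde closes the six-membered lactone, and mesylation followed by E1cB elimination with DBU should give the conjugated C8=C9 lactone, which erases the stereocentres of 12.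

Step 10
Reactants: 14 spiro enoate lactone bromide
Product: 15 cyclised lactone (ring C closed by C9–C11; C8–H as an epimer mixture; C9, C10, C13 as in the target)
Conditions: Bu3SnH (1.3 equiv) and AIBN (0.2 equiv) added over 6 h by syringe pump, benzene (5 mM), 80 °C
Reagents that add atoms: none
Why: Bu3Sn• abstracts bromine from C11 and the primary radical adds to C9, the β-carbon of the α-substituted unsaturated δ-lactone, after which the tertiary α-lactonyl C8 radical takes hydrogen from Bu3SnH; this is a reductive Giese-type radical cyclisation, the closest known type being endo cyclisations of ω-haloalkyl α-substituted acrylates and 2-alkyl enones. Ring C (C8, C9, C11, C12, C13, C14) closes in the 6-endo-trig mode, because 5-exo attack would hit the fully substituted, electron-poor α-carbon C8 and give an unstabilised radical. The new stereocentre C9 is controlled by the adjacent quaternary spiro carbon C10: the chain should approach the face of C8=C9 that carries the flat C1 carbonyl, anti to the bulky C5 (a CH flanked by CMe2 and the vinyl group), and a chair transition state with the C13 acetamide arm equatorial leads to the same C9 configuration, so both elements reinforce. C8 is formed without control, which does not matter because it is planarised in step 11. The step needs cyclisation to outrun direct reduction of the C11 radical, which slow addition of the stannane at high dilution should secure; the vinyl group, the ring-A enone and the Weinreb amide are poor acceptors for this radical.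

Step 11
Reactants: 15 cyclised lactone
Product: 16 β-keto lactone with the bicyclo[3.2.1]octan-15-one (C16 = CH2; ring A still the 5-vinyl enone)
Conditions: LiHMDS (1.5 equiv), THF, −78 to −20 °C; aq. NH4Cl
Reagents that add atoms: none
Why: Intramolecular Claisen-type C-acylation of the lactone enolate (C8–H is about eight pK units more acidic than the amide α-CH2) by the Weinreb amide in a 5-(enolexo)-exo-trig closure should build the cyclopentanone, the chelated tetrahedral intermediate preventing retro-Claisen cleavage, and the C8 configuration is dictated by the bridge because the C13 arm can reach only one face of the enolate.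

Step 12
Reactants: 16 β-keto lactone
Product: 17 16-hydroxy ketone (exo-OH)
Conditions: KHMDS, THF, −78 °C; 2-(phenylsulfonyl)-3-phenyloxaziridine; aq. NH4Cl
Reagents that add atoms: Davis oxaziridine, O=S(=O)(c1ccccc1)N1OC1c1ccccc1
Why: Davis oxidation of the potassium enolate, which can form only towards C16 (C8 is quaternary; ring A and the lactone have no α-hydrogen), should give the α-ketol by attack on the open exo face, the C16 configuration being irrelevant.

Step 13
Reactants: 17 16-hydroxy ketone
Product: 18 15,16-dione
Conditions: Dess–Martin periodinane, NaHCO3, CH2Cl2, rt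
Reagents that add atoms: none
Why: Dess–Martin oxidation of the secondary α-ketol gives the non-enolisable 1,2-diketone.

Step 14
Reactants: 18 15,16-dione
Product: 19 16-hydroxy-16-methyl-15-ketone (methyl exo, hydroxyl endo; ring A still the 5-vinyl enone)
Conditions: MeTi(OiPr)3 (1.5 equiv), Et2O/THF, −50 to −20 °C; aqueous work-up
Reagents that add atoms: methyltitanium triisopropoxide, C[Ti](OC(C)C)(OC(C)C)OC(C)C
Why: Reetz-type chemoselective addition of MeTi(OiPr)3 to the highly electrophilic 1,2-dione should occur at C16, the carbonyl not flanked by the quaternary C8, and from the exo face (side of the C14 methylene bridge, the endo face being screened by the axial hydrogen on C11), which places methyl exo and hydroxyl endo as required.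

Step 15
Reactants: 19 tertiary alcohol with C5 vinyl group
Product: 20 C6 aldehyde
Conditions: O3, CH2Cl2, −78 °C (Sudan Red 7B end-point); PPh3
Reagents that add atoms: ozone, [O-][O+]=O
Why: Ozonolysis should be selective for the electron-rich terminal vinyl group over the conjugated, electron-poor ring-A enone when ozone is dosed to the indicator end-point.

Step 16
Reactants: 20 C6 aldehyde
Product: 22 CNP0538153.1, (3S,5S,8S,9S,10S,13R,16R) in the numbering of the remark, via hydroxy enone 21 (not isolated)
Conditions: NaBH4 (0.5 equiv), CH2Cl2/MeOH, −78 °C; then DBU (cat.), CH2Cl2, rt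
Reagents that add atoms: none
Why: Low-temperature borohydride reduction is selective for the aldehyde over the hindered and conjugated ketones, and base-catalysed intramolecular oxa-Michael addition (5-exo-trig) of the C6 hydroxyl to the C2=C3 enone then closes the ether bridge, the C3 configuration being forced because the oxygen can reach C3 only on the face of C6.

**Compound list**

1 | 4,4-dimethylcyclohexa-2,5-dien-1-one | CC1(C)C=CC(=O)C=C1 | starting material
2 | (5S)-5-ethenyl-4,4-dimethylcyclohex-2-en-1-one | CC1(C)C=CC(=O)C[C@H]1C=C | intermediate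
3 | O-trimethylsilyl dienol ether of 2 (C1=C6 and C2=C3 double bonds, C5 unchanged) | CC1(C)C=CC(O[Si](C)(C)C)=C[C@H]1C=C | intermediate
4 | (5R,6S)-6-(dimethoxymethyl)-5-ethenyl-4,4-dimethylcyclohex-2-en-1-one (acetal trans to vinyl) | CC1(C)C=CC(=O)[C@H](C(OC)OC)[C@H]1C=C | intermediate
5 | (5S,6S)-6-(dimethoxymethyl)-5-ethenyl-6-(hydroxymethyl)-4,4-dimethylcyclohex-2-en-1-one (CH2OH trans to vinyl) | CC1(C)C=CC(=O)[C@](C(OC)OC)(CO)[C@H]1C=C | intermediate
6 | 2-(4-oxocyclohexyl)acetic acid | OC(=O)CC1CCC(=O)CC1 | starting material
7 | N-methoxy-N-methyl-2-(4-oxocyclohexyl)acetamide | CON(C)C(=O)CC1CCC(=O)CC1 | intermediate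
8 | N-methoxy-N-methyl-2-[(4S)-7-oxooxepan-4-yl]acetamide | CON(C)C(=O)C[C@@H]1CCOC(=O)CC1 | intermediate
9 | (4R)-6-bromo-4-{2-[methoxy(methyl)amino]-2-oxoethyl}hexanoic acid | CON(C)C(=O)C[C@H](CCBr)CCC(=O)O | intermediate
10 | [(1S,6S)-1-(dimethoxymethyl)-6-ethenyl-5,5-dimethyl-2-oxocyclohex-3-en-1-yl]methyl (4R)-6-bromo-4-{2-[methoxy(methyl)amino]-2-oxoethyl}hexanoate | CC1(C)C=CC(=O)[C@](C(OC)OC)(COC(=O)CC[C@@H](CCBr)CC(=O)N(C)OC)[C@H]1C=C | intermediate
11 | [(1S,6S)-6-ethenyl-1-formyl-5,5-dimethyl-2-oxocyclohex-3-en-1-yl]methyl (4R)-6-bromo-4-{2-[methoxy(methyl)amino]-2-oxoethyl}hexanoate | CC1(C)C=CC(=O)[C@](C=O)(COC(=O)CC[C@@H](CCBr)CC(=O)N(C)OC)[C@H]1C=C | intermediate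
12 | spiro β-hydroxy δ-lactone, aldol adduct (C9–OH; C8 and C9 as epimer mixture) | CC1(C)C=CC(=O)[C@]2(COC(=O)C(C[C@@H](CCBr)CC(=O)N(C)OC)C2O)[C@H]1C=C | intermediate
13 | C9 methanesulfonate of 12 | CC1(C)C=CC(=O)[C@]2(COC(=O)C(C[C@@H](CCBr)CC(=O)N(C)OC)C2OS(C)(=O)=O)[C@H]1C=C | intermediate
14 | spiro α,β-unsaturated δ-lactone (C8=C9) on the 5-vinyl-4,4-dimethylcyclohexenone, C8 bearing the (2R)-4-bromo-2-{2-[methoxy(methyl)amino]-2-oxoethyl}butyl chain | CC1(C)C=CC(=O)[C@]2(COC(=O)C(C[C@@H](CCBr)CC(=O)N(C)OC)=C2)[C@H]1C=C | intermediate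
15 | ring-C-closed lactone: cyclohexane fused to the spiro lactone at C8–C9, C13 bearing CH2C(O)N(OMe)Me, C8–H epimers | CC1(C)C=CC(=O)[C@]2(COC(=O)C3C[C@H](CC(=O)N(C)OC)CC[C@H]32)[C@H]1C=C | intermediate
16 | spiro β-keto lactone with bicyclo[3.2.1]octan-15-one (C16 H2), ring A as 5-vinyl enone | CC1(C)C=CC(=O)[C@]2(COC(=O)[C@@]34C[C@@H](CC[C@H]32)CC4=O)[C@H]1C=C | intermediate
17 | 16-hydroxy derivative of 16 (exo-OH) | CC1(C)C=CC(=O)[C@]2(COC(=O)[C@@]34C[C@@H](CC[C@H]32)[C@H](O)C4=O)[C@H]1C=C | intermediate
18 | 15,16-dione | CC1(C)C=CC(=O)[C@]2(COC(=O)[C@@]34C[C@@H](CC[C@H]32)C(=O)C4=O)[C@H]1C=C | intermediate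
19 | 16-hydroxy-16-methyl-15-ketone (exo-CH3, endo-OH), ring A as 5-vinyl enone | CC1(C)C=CC(=O)[C@]2(COC(=O)[C@@]34C[C@@H](CC[C@H]32)[C@@](C)(O)C4=O)[C@H]1C=C | intermediate
20 | C6 aldehyde (formyl on C5 in place of vinyl) | CC1(C)C=CC(=O)[C@]2(COC(=O)[C@@]34C[C@@H](CC[C@H]32)[C@@](C)(O)C4=O)[C@H]1C=O | intermediate
21 | C6 primary alcohol (hydroxymethyl on C5), ring A enone | CC1(C)C=CC(=O)[C@]2(COC(=O)[C@@]34C[C@@H](CC[C@H]32)[C@@](C)(O)C4=O)[C@H]1CO | intermediate
22 | CNP0538153.1: 3,6-epoxy-16-hydroxy-1,15-dioxo 7,20-lactone, (3S,5S,8S,9S,10S,13R,16R) | CC1(C)[C@@H]2CC(=O)[C@]3(COC(=O)[C@@]45C[C@@H](CC[C@H]43)[C@@](C)(O)C5=O)[C@H]1CO2 | target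

**Totals.** 16 steps in all. Longest linear sequence: 13 steps (steps 1–3 and 7–16, from 1); steps 4–6 make acid 9 in a 3-step branch.

**Steps most likely to fail, with fallbacks.**

Step 10: the primary C11 radical may be reduced before it adds to the hindered C9, or it may add with poor facial selectivity. The fallback replaces the radical by an anionic ring closure. It sets out from 14: exchange of bromide for nitro (NaNO2, phloroglucinol, DMF) gives nitroalkane F1; DBU in MeCN should then bring about a reversible 6-endo intramolecular nitro-Michael addition to C9 under thermodynamic control to give nitro lactone F2; radical denitration (Bu3SnH, AIBN, toluene, 110 °C) comes back to 15.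

Step 11: C-acylation at the congested tertiary C8 may be slower than base-induced breakdown of the N-methoxy amide or conjugate addition of the enolate to the ring-A enone. The fallback generates the C8 enolate by reduction instead of deprotonation. It sets out from 15: the ketene silyl acetal (LiHMDS, TMSCl, −78 °C) is brominated with NBS to α-bromo lactone F3; SmI2 (THF, −78 °C) should give a samarium(III) enolate that is acylated by the chelated Weinreb amide in a Reformatsky-type closure, coming back at 16.

Step 1: transfer of the vinyl group to the neopentyl-type β-carbon may be slow, may run on to double addition, or may give low enantioselectivity. The fallback brings in C6 by iminium catalysis. It sets out from 1: a primary-amine salt (9-amino-9-deoxy-epi-cinchona type) should catalyse enantioselective Michael addition of nitromethane to give nitromethyl enone F4; a reductive Nef reaction (NaOMe, then buffered TiCl3) gives aldehyde F5; Wittig methylenation (Ph3P=CH2, THF, −78 °C) comes back to 2.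

**Further compounds**

F1 | step 10 | nitro analogue of 14 (NO2 on C11 in place of Br) | CC1(C)C=CC(=O)[C@]2(COC(=O)C(C[C@@H](CC[N+](=O)[O-])CC(=O)N(C)OC)=C2)[C@H]1C=C
F2 | step 10 | 11-nitro derivative of 15 (C8 and C11 epimers) | CC1(C)C=CC(=O)[C@]2(COC(=O)C3C[C@H](CC(=O)N(C)OC)CC([N+](=O)[O-])[C@H]32)[C@H]1C=C
F3 | step 11 | 8-bromo derivative of 15 (α-bromo lactone) | CC1(C)C=CC(=O)[C@]2(COC(=O)C3(Br)C[C@H](CC(=O)N(C)OC)CC[C@H]32)[C@H]1C=C
F4 | step 1 | 4,4-dimethyl-5-(nitromethyl)cyclohex-2-en-1-one (C5 as in 2) | CC1(C)C=CC(=O)C[C@H]1C[N+](=O)[O-]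
F5 | step 1 | 6,6-dimethyl-5-oxocyclohex-3-ene-1-carbaldehyde numbered from the formyl carbon, i.e. 2 with CHO in place of vinyl | CC1(C)C=CC(=O)C[C@H]1C=O
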